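Ring A (C1 CO2H, C2 OH, C3 prenyl, C4-H, C5-H, C6 O-aryl) is disconnected at C1–C2 and C5–C6. The feature exploited is that the C2–C5 segment matches C3–C6 of 3-hydroxy-4-prenyl-2-pyrone substituent for substituent. C1 and C6 map onto an alkyne capped by the ester at one end and by the ring B aryloxy group at the other. One amine-promoted [4+2] cycloaddition with CO2 loss builds ring A with all four substituents in place. The crowded ether oxygen is attached beforehand at an sp carbon, which removes any hindered aryl C–O coupling. The precursors are this pyrone and an allyl 3-aryloxypropiolate (MOM and TBS on ring B). The allyl ester frees the hindered acid without hydrolysis.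

Key step: step 11

Remark: the target has no stereocentre and no stereogenic double bond, so only constitution has to be controlled; stereocentres in transient intermediates are racemic and are erased.

Step 1
Reactants: 1 creosol (2-methoxy-4-methylphenol)
Product: 2 2-hydroxy-3-methoxy-5-methylbenzaldehyde
Conditions: MgCl2, Et3N, (CH2O)n, MeCN, reflux; then 1 M HCl
Reagents that add atoms: paraformaldehyde (formaldehyde unit), C=O
Why: Casnati–Skattebøl ortho-formylation: the magnesium phenoxide delivers formaldehyde within a chelate to the only free ortho carbon (the para carbon carries the methyl group), and a second formaldehyde takes up hydride from the benzylic alkoxide to give the aldehyde.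

Step 2
Reactants: 2 2-hydroxy-3-methoxy-5-methylbenzaldehyde
Product: 3 2,3-dihydroxy-5-methylbenzaldehyde
Conditions: BBr3 (2.5 equiv), CH2Cl2, −78 °C → rt; then H2O
Reagents that add atoms: none
Why: Lewis-acid ether cleavage: BBr3 binds the methoxy oxygen and bromide removes the methyl group by SN2 attack, a standard conversion of 3-methoxysalicylaldehydes into 2,3-dihydroxybenzaldehydes that leaves the formyl and aryl methyl groups untouched.

Step 3
Reactants: 3 2,3-dihydroxy-5-methylbenzaldehyde
Product: 4 2-hydroxy-3-(methoxymethoxy)-5-methylbenzaldehyde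
Conditions: NaH (2.1 equiv), THF–DMSO, 0 °C → rt; MOMCl (1.0 equiv), 0 °C
Reagents that add atoms: chloromethyl methyl ether (MOMCl), COCCl
Why: Williamson-type alkylation of the catecholate dianion: the C3 oxide is neither conjugated with nor chelated to the formyl group and is therefore the more nucleophilic oxygen, so one equivalent of MOMCl caps it and leaves the C2 phenol, the future diaryl ether oxygen, free.

Step 4
Reactants: 4 2-hydroxy-3-(methoxymethoxy)-5-methylbenzaldehyde
Product: 5 2-(hydroxymethyl)-6-(methoxymethoxy)-4-methylphenol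
Conditions: NaBH4, THF–MeOH, 0 °C; pH 7 work-up
Reagents that add atoms: none
Why: Borohydride reduction of an aromatic aldehyde, to which the MOM acetal is inert; the near-neutral work-up avoids ortho-quinone methide formation from the salicyl alcohol.

Step 5
Reactants: 5 2-(hydroxymethyl)-6-(methoxymethoxy)-4-methylphenol
Product: 6 2-[(tert-butyldimethylsilyloxy)methyl]-6-(methoxymethoxy)-4-methylphenol
Conditions: TBSCl (1.05 equiv), imidazole, CH2Cl2, 0 °C
Reagents that add atoms: tert-butyldimethylsilyl chloride (TBSCl), CC(C)(C)[Si](C)(C)Cl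
Why: Imidazole-promoted silylation is governed by sterics: the primary benzylic hydroxyl reacts ahead of the phenol, which is flanked by two ortho substituents and hydrogen-bonded to the MOM oxygen.

Step 6
Reactants: 6 2-[(tert-butyldimethylsilyloxy)methyl]-6-(methoxymethoxy)-4-methylphenol; 7 trichloroethylene
Product: 9 2-[(E)-1,2-dichloroethenyloxy]-1-[(tert-butyldimethylsilyloxy)methyl]-3-(methoxymethoxy)-5-methylbenzene, via dichloroacetylene 8 (not isolated)
Conditions: 7 (2 equiv), K2CO3, DMF, 70 °C
Reagents that add atoms: trichloroethylene 7, ClC=C(Cl)Cl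
Why: Base-induced dehydrochlorination of 7 gives 8 in low stationary concentration, and anti addition of the phenoxide gives the (E)-dichlorovinyl ether, the established dichlorovinylation of phenols; the C–O bond forms at an unhindered sp carbon, so the two ortho groups of 6 matter little.

Step 7
Reactants: 9 2-[(E)-1,2-dichloroethenyloxy]-1-[(tert-butyldimethylsilyloxy)methyl]-3-(methoxymethoxy)-5-methylbenzene; 10 allyl chloroformate
Product: 13 allyl 3-[2-(methoxymethoxy)-4-methyl-6-[(tert-butyldimethylsilyloxy)methyl]phenoxy]prop-2-ynoate, via aryloxychloroacetylene 11 (not isolated), via lithium aryloxyacetylide 12 (not isolated)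
Conditions: n-BuLi (2.1 equiv), THF, −78 → −40 °C; 10 (1.5 equiv), −78 → −20 °C; pH 7 buffer; Et3N-deactivated SiO2
Reagents that add atoms: allyl chloroformate 10, C=CCOC(=O)Cl
Why: Dehydrochlorination to 11, Li/Cl exchange to 12 and C-acylation by a chloroformate is the established dichlorovinyl ether route to substituted ynol ethers, and both lithiation events are far faster at −78 °C than MOM-directed ortho-lithiation; the allyl ester is chosen because a 2,6-disubstituted benzoate resists saponification whereas zerovalent palladium later cleaves it at the allyl carbon.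

Step 8
Reactants: 14 3-hydroxy-2H-pyran-2-one; 15 3-chloro-3-methylbut-1-yne
Product: 16 3-[(2-methylbut-3-yn-2-yl)oxy]-2H-pyran-2-one
Conditions: CuCl2·2H2O (1 mol %), DBU (1.3 equiv), MeCN, 0 °C
Reagents that add atoms: 3-chloro-3-methylbut-1-yne 15, C#CC(C)(C)Cl
Why: Copper-catalysed propargylic etherification of an acidic phenol-type hydroxyl: DBU and the copper salt turn 15 into a copper allenylidene that the pyrone oxide captures at the tertiary carbon, which makes the quaternary C–O bond that SN2 alkylation cannot and avoids the branched/linear ambiguity of an allyl electrophile.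

Step 9
Reactants: 16 3-[(2-methylbut-3-yn-2-yl)oxy]-2H-pyran-2-one
Product: 17 3-[(2-methylbut-3-en-2-yl)oxy]-2H-pyran-2-one
Conditions: H2 (1 atm), Pd/CaCO3 poisoned with Pb(OAc)2, quinoline, EtOAc, rt, stopped after 1 equiv H2
Reagents that add atoms: none
Why: Lindlar semi-hydrogenation: the terminal alkyne binds the poisoned palladium surface far more strongly than the vinyl product or the conjugated pyrone, so uptake should stop after one equivalent of hydrogen.

Step 10
Reactants: 17 3-[(2-methylbut-3-en-2-yl)oxy]-2H-pyran-2-one
Product: 19 3-hydroxy-4-(3-methylbut-2-enyl)-2H-pyran-2-one, via 4-prenylpyran-2,3-dione 18 (not isolated)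
Conditions: toluene (degassed), BHT (cat.), 110 °C
Reagents that add atoms: none
Why: Claisen [3,3] rearrangement of the allyl ether of a diosphenol-type enol: the terminal CH2 of the 1,1-dimethylallyl group bonds to pyrone C4, the only carbon doubly bonded to the oxygen-bearing C3, the allyl unit is thereby inverted to prenyl, and 18 (racemic at C4) enolises at once to 19.

Step 11
Reactants: 19 3-hydroxy-4-(3-methylbut-2-enyl)-2H-pyran-2-one (1.3 equiv); 13 allyl 3-[2-(methoxymethoxy)-4-methyl-6-[(tert-butyldimethylsilyloxy)methyl]phenoxy]prop-2-ynoate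
Product: 22 allyl 2-hydroxy-3-(3-methylbut-2-enyl)-6-[2-(methoxymethoxy)-4-methyl-6-[(tert-butyldimethylsilyloxy)methyl]phenoxy]benzoate, via ammonium pyron-3-olate 20 (not isolated), via bridged bicyclic lactone 21 (not isolated)
Conditions: i-Pr2NEt (1.0 equiv), 4 Å MS, toluene (0.2 M), 60 → 110 °C, Ar
Reagents that add atoms: none
Why: Proposed new method: i-Pr2NEt converts 19 into the ion pair 20, a 1-oxidodiene whose HOMO is raised and is largest at pyrone C6, so C6 attacks the aryloxy-bearing β-carbon of the push-pull alkyne 13 while the ester-bearing α-carbon closes on pyrone C3 in a concerted but strongly asynchronous [4+2] addition (Michael/aldol at its stepwise limit) that gives 21. The closest known reactions are the amine-promoted Diels–Alder additions of 3-hydroxy-2-pyrones to acrylates, enones and maleimides and the thermal pyrone/alkynoate cycloaddition-decarboxylation that gives salicylates; a 3-aryloxypropiolate has not been used as the two-carbon partner. Ring A closes as a six-membered carbocycle by this intermolecular [4+2] event (new bonds C1–C2 and C5–C6), and retro-[4+2] extrusion of CO2 from 21 aromatises it and makes the sequence irreversible. The two bridgehead stereocentres of 21 are locked relative to each other by the bicycle, arise as a racemate and disappear with CO2, so nothing has to be controlled. The step needs regioselectivity and carbon- rather than oxygen-attack of the oxide: the first is secured because electronics (nucleophilic C6 with electrophilic β-carbon) and sterics (the bulky aryloxy carbon meets the unsubstituted C6, not the fully substituted C3) point the same way. The second is favoured by the hydrogen-bonded ion pair in toluene, which masks the oxide oxygen, and by an amine too hindered to add to the alkyne.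

Step 12
Reactants: 22 allyl 2-hydroxy-3-(3-methylbut-2-enyl)-6-[2-(methoxymethoxy)-4-methyl-6-[(tert-butyldimethylsilyloxy)methyl]phenoxy]benzoate
Product: 23 allyl 2-hydroxy-6-[2-hydroxy-6-(hydroxymethyl)-4-methylphenoxy]-3-(3-methylbut-2-enyl)benzoate
Conditions: p-TsOH·H2O (0.3 equiv), MeOH, 40 °C; NaHCO3 quench
Reagents that add atoms: none
Why: Acid-catalysed acetal exchange and silyl ether methanolysis remove MOM and TBS in one operation, as is common for prenylated phenols; at the ester stage the C2 phenol is hydrogen-bonded to the carbonyl, which disfavours its addition to the prenyl alkene (chroman formation), and the hindered allyl ester does not transesterify.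

Step 13
Reactants: 23 allyl 2-hydroxy-6-[2-hydroxy-6-(hydroxymethyl)-4-methylphenoxy]-3-(3-methylbut-2-enyl)benzoate
Product: 24 2-hydroxy-6-[2-hydroxy-6-(hydroxymethyl)-4-methylphenoxy]-3-(3-methylbut-2-enyl)benzoic acid (CNP0140656.0)
Conditions: Pd(PPh3)4 (5 mol %), morpholine (5 equiv), THF, rt; then aq. citric acid
Reagents that add atoms: none
Why: Tsuji–Trost-type deallylation: zerovalent palladium ionises the allyl–oxygen bond, remote from the crowded carbonyl carbon, and morpholine traps the π-allyl complex, so the acid is released under neutral conditions that spare the prenyl group, the benzylic alcohol and both phenols.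

Compound list
1 | creosol (2-methoxy-4-methylphenol) | COc1cc(C)ccc1O | starting material
2 | 2-hydroxy-3-methoxy-5-methylbenzaldehyde | COc1cc(C)cc(C=O)c1O | intermediate
3 | 2,3-dihydroxy-5-methylbenzaldehyde | Cc1cc(O)c(O)c(C=O)c1 | intermediate
4 | 2-hydroxy-3-(methoxymethoxy)-5-methylbenzaldehyde | COCOc1cc(C)cc(C=O)c1O | intermediate
5 | 2-(hydroxymethyl)-6-(methoxymethoxy)-4-methylphenol | COCOc1cc(C)cc(CO)c1O | intermediate
6 | 2-[(tert-butyldimethylsilyloxy)methyl]-6-(methoxymethoxy)-4-methylphenol | COCOc1cc(C)cc(CO[Si](C)(C)C(C)(C)C)c1O | intermediate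
7 | trichloroethylene | ClC=C(Cl)Cl | starting material
8 | dichloroacetylene (formed in situ) | ClC#CCl | intermediate
9 | 2-[(E)-1,2-dichloroethenyloxy]-1-[(tert-butyldimethylsilyloxy)methyl]-3-(methoxymethoxy)-5-methylbenzene | COCOc1cc(C)cc(CO[Si](C)(C)C(C)(C)C)c1O/C(Cl)=C\Cl | intermediate
10 | allyl chloroformate | C=CCOC(=O)Cl | starting material
11 | 2-(chloroethynyloxy)-1-[(tert-butyldimethylsilyloxy)methyl]-3-(methoxymethoxy)-5-methylbenzene | ClC#COc1c(OCOC)cc(C)cc1CO[Si](C)(C)C(C)(C)C | intermediate
12 | lithium 2-[2-(methoxymethoxy)-4-methyl-6-[(tert-butyldimethylsilyloxy)methyl]phenoxy]acetylide | [Li]C#COc1c(OCOC)cc(C)cc1CO[Si](C)(C)C(C)(C)C | intermediate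
13 | allyl 3-[2-(methoxymethoxy)-4-methyl-6-[(tert-butyldimethylsilyloxy)methyl]phenoxy]prop-2-ynoate | C=CCOC(=O)C#COc1c(OCOC)cc(C)cc1CO[Si](C)(C)C(C)(C)C | intermediate
14 | 3-hydroxy-2H-pyran-2-one | O=C1OC=CC=C1O | starting material
15 | 3-chloro-3-methylbut-1-yne | C#CC(C)(C)Cl | starting material
16 | 3-[(2-methylbut-3-yn-2-yl)oxy]-2H-pyran-2-one | C#CC(C)(C)OC1=CC=COC1=O | intermediate
17 | 3-[(2-methylbut-3-en-2-yl)oxy]-2H-pyran-2-one | C=CC(C)(C)OC1=CC=COC1=O | intermediate
18 | 4-(3-methylbut-2-enyl)-2H-pyran-2,3(4H)-dione (racemic, transient) | CC(C)=CCC1C=COC(=O)C1=O | intermediate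
19 | 3-hydroxy-4-(3-methylbut-2-enyl)-2H-pyran-2-one | CC(C)=CCC1=C(O)C(=O)OC=C1 | intermediate
20 | N-ethyldiisopropylammonium 4-(3-methylbut-2-enyl)-2-oxo-2H-pyran-3-olate | CC(C)=CCC1=C([O-])C(=O)OC=C1.CC[NH+](C(C)C)C(C)C | intermediate
21 | allyl 4-hydroxy-5-(3-methylbut-2-enyl)-3-oxo-7-aryloxy-2-oxabicyclo[2.2.2]octa-5,7-diene-8-carboxylate, aryl = 2-(methoxymethoxy)-4-methyl-6-[(tert-butyldimethylsilyloxy)methyl]phenyl (racemic, one enantiomer drawn) | O=C1O[C@H]2C=C(CC=C(C)C)[C@]1(O)C(C(=O)OCC=C)=C2Oc1c(OCOC)cc(C)cc1CO[Si](C)(C)C(C)(C)C | intermediate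
22 | allyl 2-hydroxy-3-(3-methylbut-2-enyl)-6-[2-(methoxymethoxy)-4-methyl-6-[(tert-butyldimethylsilyloxy)methyl]phenoxy]benzoate | C=CCOC(=O)c1c(O)c(CC=C(C)C)ccc1Oc1c(OCOC)cc(C)cc1CO[Si](C)(C)C(C)(C)C | intermediate
23 | allyl 2-hydroxy-6-[2-hydroxy-6-(hydroxymethyl)-4-methylphenoxy]-3-(3-methylbut-2-enyl)benzoate | C=CCOC(=O)c1c(O)c(CC=C(C)C)ccc1Oc1c(O)cc(C)cc1CO | intermediate
24 | 2-hydroxy-6-[2-hydroxy-6-(hydroxymethyl)-4-methylphenoxy]-3-(3-methylbut-2-enyl)benzoic acid | CC(C)=CCc1ccc(Oc2c(O)cc(C)cc2CO)c(C(=O)O)c1O | target

Total step count: 13. Longest linear sequence: 10 steps (steps 1–7, then 11–13); the pyrone branch (steps 8–10) is convergent.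

Steps most likely to fail

Step 11 (the labelled step). The donor oxygen lowers the dienophilicity of the alkyne. Three processes may then outrun the cycloaddition: conjugate addition of the oxide oxygen to the β-carbon, exchange of the aryloxide by addition–elimination, and base-induced self-reaction of the pyrone. The fallback uses known chemistry, sets out from 6 and rejoins at 24. It makes the diaryl ether by nucleophilic aromatic substitution and adds the prenyl group by an aromatic Claisen rearrangement. Phenol 6 and 2,6-difluorobenzaldehyde (K2CO3, DMF, 80 °C) should give the fluoro diaryl ether aldehyde F1. The remaining fluoride is displaced by the potassium alkoxide of 2-methylbut-3-en-2-ol (KH, THF, 0 °C → rt) to give the 1,1-dimethylallyl aryl ether aldehyde F2. Heating (toluene or N,N-diethylaniline, 130 °C) moves the allyl unit with inversion to the only free ortho carbon and gives the 3-prenylsalicylaldehyde F3. Pinnick oxidation (NaClO2, NaH2PO4, large excess of 2-methylbut-2-ene, t-BuOH–H2O) gives the protected salicylic acid F4. The conditions of step 12 then remove MOM and TBS to reach 24.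

Step 7. The acetylide may add a second time to the newly formed ynoate. Ortho-lithiation next to the MOM ether may compete if the temperature drifts. The push-pull alkyne may also hydrate during work-up or chromatography. The fallback sets out from 9 and rejoins at 13. The lithiation sequence (through 11 and 12) is quenched with water to give the neutral, purifiable terminal aryloxyacetylene F5. The carboxyl carbon is then introduced by silver iodide (AgI)-catalysed carboxylation under CO2 (1 atm) with Cs2CO3 in DMF, which gives caesium 3-aryloxypropiolate F6. This salt is O-alkylated in the same flask with allyl bromide to give 13. No organolithium or acylating agent is present when the ynoate appears.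

Step 8. DBU may open or oligomerise the lactone. The weakly nucleophilic pyrone oxide may also capture the copper allenylidene too slowly, so that the tertiary chloride is consumed by elimination. The fallback sets out from 14 and rejoins at 17, bypassing steps 8 and 9. 2-Methylbut-3-en-2-ol is converted (n-BuLi, Boc2O, THF) into tert-butyl 2-methylbut-3-en-2-yl carbonate F7. Decarboxylative Tsuji–Trost O-allylation of 14 with it (Pd(PPh3)4, THF, 0–5 °C) should give the branched ether 17 directly. It must be stopped early, so that re-ionisation to the linear ether does not set in.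

Further compounds
F1 | step 11 | 2-fluoro-6-[2-(methoxymethoxy)-4-methyl-6-[(tert-butyldimethylsilyloxy)methyl]phenoxy]benzaldehyde | O=Cc1c(F)cccc1Oc1c(OCOC)cc(C)cc1CO[Si](C)(C)C(C)(C)C
F2 | step 11 | 2-[(2-methylbut-3-en-2-yl)oxy]-6-[2-(methoxymethoxy)-4-methyl-6-[(tert-butyldimethylsilyloxy)methyl]phenoxy]benzaldehyde | C=CC(C)(C)Oc1cccc(Oc2c(OCOC)cc(C)cc2CO[Si](C)(C)C(C)(C)C)c1C=O
F3 | step 11 | 2-hydroxy-3-(3-methylbut-2-enyl)-6-[2-(methoxymethoxy)-4-methyl-6-[(tert-butyldimethylsilyloxy)methyl]phenoxy]benzaldehyde | CC(C)=CCc1ccc(Oc2c(OCOC)cc(C)cc2CO[Si](C)(C)C(C)(C)C)c(C=O)c1O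
F4 | step 11 | 2-hydroxy-3-(3-methylbut-2-enyl)-6-[2-(methoxymethoxy)-4-methyl-6-[(tert-butyldimethylsilyloxy)methyl]phenoxy]benzoic acid | CC(C)=CCc1ccc(Oc2c(OCOC)cc(C)cc2CO[Si](C)(C)C(C)(C)C)c(C(=O)O)c1O
F5 | step 7 | 2-(ethynyloxy)-1-[(tert-butyldimethylsilyloxy)methyl]-3-(methoxymethoxy)-5-methylbenzene | C#COc1c(OCOC)cc(C)cc1CO[Si](C)(C)C(C)(C)C
F6 | step 7 | caesium 3-[2-(methoxymethoxy)-4-methyl-6-[(tert-butyldimethylsilyloxy)methyl]phenoxy]prop-2-ynoate | [Cs+].[O-]C(=O)C#COc1c(OCOC)cc(C)cc1CO[Si](C)(C)C(C)(C)C
F7 | step 8 | tert-butyl 2-methylbut-3-en-2-yl carbonate | C=CC(C)(C)OC(=O)OC(C)(C)C
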